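The route rests on the indane bond C-1–C-7a: C-7a belongs to resorcinol ring A and stands meta to both of its oxygens, where no Friedel–Crafts closure can reach, while C-1 is the methine that later carries the diarylmethine of the eight-membered ring. The lactone oxygen of 5,7-dimethoxycoumarin marks C-7a: enantioselective 4-arylation, 3-arylation with a dihydrobenzofuran bromide and one-carbon homologation give a phenol triflate bearing a CH2CHO chain. One palladium-catalysed enolate arylation then trades the C–O bond for the C–C bond, closes the five-membered ring (C-1, C-2, C-3, C-3a, C-7a) and leaves C-1 epimerisable, so it settles all-trans. A benzylic cation closes the eight-membered ring.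

Key step: step 11

Labels: indane atoms are numbered as in 22; ring A = resorcinol ring of the indane, ring B = 3,5-dimethoxyphenyl group on the dihydrobenzofuran, ring C = benzo ring of the dihydrobenzofuran; DBF = (2R,3R)-3-(3,5-dimethoxyphenyl)-6-methoxy-2-(4-methoxyphenyl)-2,3-dihydro-1-benzofuran-4-yl; HFIP = 1,1,1,3,3,3-hexafluoropropan-2-ol.

Assumption: the sense of asymmetric induction in step 6 is taken from the behaviour of simpler substrates; should it prove opposite, the antipode of the ligand is used. For step 5, whichever enantiomer of sulfide 7 gives the drawn configuration of 11 is taken.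

Step 1
Reactants: 1 2-bromo-4,6-dimethoxybenzaldehyde
Product: 2 2-bromo-6-hydroxy-4-methoxybenzaldehyde
Conditions: BCl3 (1.2 equiv), CH2Cl2, −78 to 0 °C; then H2O
Reagents that add atoms: none
Why: Lewis-acid ether cleavage in which boron, chelated between the formyl oxygen and the ortho methoxy group, should remove only that methyl group and leave the para methoxy group.

Step 2
Reactants: 2 2-bromo-6-hydroxy-4-methoxybenzaldehyde; 3 3,5-dimethoxyphenylmagnesium chloride
Product: 4 3-bromo-2-[(3,5-dimethoxyphenyl)(hydroxy)methyl]-5-methoxyphenol (racemic carbinol)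
Conditions: 3 (2.3 equiv), THF, 0 °C to rt; aq. NH4Cl
Reagents that add atoms: 3,5-dimethoxyphenylmagnesium chloride (3), COc1cc(OC)cc([Mg]Cl)c1
Why: Grignard addition, the first equivalent forming the magnesium phenoxide and the second adding to the aldehyde; the carbinol centre is racemic and is erased in step 5.

Step 3
Reactants: 4 3-bromo-2-[(3,5-dimethoxyphenyl)(hydroxy)methyl]-5-methoxyphenol; 5 sodium 4-methylbenzenesulfinate
Product: 6 3-bromo-2-[(3,5-dimethoxyphenyl)(4-methylbenzenesulfonyl)methyl]-5-methoxyphenol (racemic)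
Conditions: 5 (1.5 equiv), HCO2H, CH2Cl2/H2O, rt
Reagents that add atoms: sodium 4-methylbenzenesulfinate (5), [Na+].[O-]S(=O)c1ccc(C)cc1
Why: Acid ionises the ortho-hydroxybenzhydrol to its ortho-quinone methide, which the sulfinate captures at sulfur (SN1-type substitution) to give a bench-stable quinone methide precursor.

Step 4
Reactants: 7 4,7,7-trimethyl-6-thiabicyclo[3.2.1]octane (isothiocineole); 8 4-methoxybenzyl bromide
Product: 9 6-(4-methoxybenzyl)-4,7,7-trimethyl-6-thiabicyclo[3.2.1]octan-6-ium trifluoromethanesulfonate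
Conditions: 8 (1.5 equiv), LiOSO2CF3 (5 equiv), CH2Cl2/H2O, rt
Reagents that add atoms: 4-methoxybenzyl bromide (8), COc1ccc(CBr)cc1; lithium trifluoromethanesulfonate, [Li+].[O-]S(=O)(=O)C(F)(F)F
Why: S-Alkylation of the sulfide (SN2) with anion exchange to the non-nucleophilic triflate should give the chiral benzylsulfonium salt as a single sulfur diastereomer.

Step 5
Reactants: 6 3-bromo-2-[(3,5-dimethoxyphenyl)(4-methylbenzenesulfonyl)methyl]-5-methoxyphenol; 9 the sulfonium triflate, of the handedness that delivers (2R,3R)-11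
Product: 11 (2R,3R)-4-bromo-3-(3,5-dimethoxyphenyl)-6-methoxy-2-(4-methoxyphenyl)-2,3-dihydro-1-benzofuran, via ortho-quinone methide 10 (not isolated)
Conditions: Cs2CO3 (3 equiv), MeCN, 0 °C to rt
Reagents that add atoms: none
Why: Sulfur-ylide formal [4+1] annulation: base eliminates sulfinate from 6 to give 10 and deprotonates 9, the ylide adds to the methide carbon and the phenoxide displaces the sulfide (5-exo-tet), which should give the trans ring through the anti betaine and the (2R,3R) configuration through the face-differentiated ylide of the isothiocineole salt.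

Step 6
Reactants: 12 5,7-dimethoxycoumarin; 13 4-methoxyphenylboronic acid
Product: 14 (4S)-5,7-dimethoxy-4-(4-methoxyphenyl)-3,4-dihydro-2H-chromen-2-one
Conditions: 13 (4 equiv), Rh(acac)(C2H4)2 (3 mol%), (S)-SEGPHOS (3.3 mol%), dioxane/H2O 10:1, 60 °C
Reagents that add atoms: 4-methoxyphenylboronic acid (13), COc1ccc(cc1)B(O)O
Why: Hayashi–Miyaura conjugate addition, in which the aryl complex of monovalent rhodium adds to the coumarin face chosen by the (S)-bisphosphine and water protonates the oxa-π-allyl species, should set C-4 as S.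

Step 7
Reactants: 14 (4S)-5,7-dimethoxy-4-(4-methoxyphenyl)-3,4-dihydro-2H-chromen-2-one; 11 the benzofuranyl bromide
Product: 16 (3S,4S)-3-DBF-5,7-dimethoxy-4-(4-methoxyphenyl)-3,4-dihydro-2H-chromen-2-one, via chlorozinc enolate 15 (not isolated)
Conditions: LiN(SiMe3)2 (1.1 equiv), THF, −78 °C; ZnCl2 (1.2 equiv), −78 °C to rt; 11 (1.0 equiv), Pd(dba)2 (5 mol%), P(t-Bu)3 (10 mol%), 60 °C
Reagents that add atoms: none
Why: Palladium-catalysed α-arylation of a zinc enolate (oxidative addition of zerovalent palladium to 11, transmetallation, reductive elimination), in which the aryl group should enter anti to the C-4 aryl and the acidic C-3 proton lets any cis isomer equilibrate to the 3,4-trans lactone.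

Step 8
Reactants: 16 (3S,4S)-3-DBF-5,7-dimethoxy-4-(4-methoxyphenyl)-3,4-dihydro-2H-chromen-2-one
Product: 17 (3S,4S)-3-DBF-5,7-dimethoxy-4-(4-methoxyphenyl)-3,4-dihydro-2H-chromen-2-ol (both anomers)
Conditions: i-Bu2AlH (1.1 equiv), CH2Cl2, −78 °C; aq. potassium sodium tartrate
Reagents that add atoms: none
Why: Partial hydride reduction of the aryl lactone should stop at the lactol because the tetrahedral aluminate survives at −78 °C; the anomeric centre is irrelevant.

Step 9
Reactants: 17 the lactol; 18 (methoxymethyl)triphenylphosphonium chloride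
Product: 20 2-[(1S,2R)-2-DBF-4-methoxy-1-(4-methoxyphenyl)but-3-en-1-yl]-3,5-dimethoxyphenyl trifluoromethanesulfonate (E/Z mixture), via potassium phenoxide 19 (not isolated)
Conditions: 18 (2.2 equiv), KN(SiMe3)2 (3.2 equiv), THF, −78 to 0 °C; then PhNTf2 (3 equiv), 0 °C to rt
Reagents that add atoms: (methoxymethyl)triphenylphosphonium chloride (18), COC[P+](c1ccccc1)(c1ccccc1)c1ccccc1.[Cl-]; N-phenylbis(trifluoromethanesulfonimide), O=S(=O)(N(c1ccccc1)S(=O)(=O)C(F)(F)F)C(F)(F)F
Why: Wittig olefination of the ring-opened hydroxy aldehyde form of the lactol adds the last skeletal carbon as an enol ether and frees the ring-A phenoxide, which is triflated in the same flask; low temperature and excess ylide should keep the α-aryl aldehyde from enolising, so the two methines stay as set.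

Step 10
Reactants: 20 the enol ether triflate
Product: 21 2-[(1S,2S)-2-DBF-1-(4-methoxyphenyl)-4-oxobutyl]-3,5-dimethoxyphenyl trifluoromethanesulfonate
Conditions: 2 M aq. HCl, THF, rt
Reagents that add atoms: water, O
Why: Acid hydrolysis of the methyl enol ether (C-protonation, hemiacetal, loss of methanol) unveils the CH2CHO chain, while the aryl triflate and the benzofuran ether should be inert to dilute acid.

Step 11
Reactants: 21 2-[(1S,2S)-2-DBF-1-(4-methoxyphenyl)-4-oxobutyl]-3,5-dimethoxyphenyl trifluoromethanesulfonate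
Product: 22 (1S,2R,3S)-2-DBF-4,6-dimethoxy-3-(4-methoxyphenyl)-2,3-dihydro-1H-indene-1-carbaldehyde (all-trans)
Conditions: Pd(OAc)2 (5 mol%), rac-BINAP (7.5 mol%), Cs2CO3 (1.5 equiv), dioxane, 80 °C, degassed
Reagents that add atoms: none
Why: Zerovalent palladium inserts into the aryl C–OTf bond at C-7a, Cs2CO3 forms the aldehyde enolate, and the C-bound palladium enolate (a six-membered palladacycle) reductively eliminates to make the C-7a–C-1 bond. The closest known reaction is the palladium-catalysed intramolecular α-arylation of aldehydes and ketones. The indane ring closes in a 5-exo sense, the enolate carbon attacking the ipso carbon while the formyl group stays outside the ring. The new stereocentre C-1 is α to the formyl group and benzylic, so carbonate should equilibrate it through the enolate to the isomer with CHO trans to the C-2 aryl (itself trans to the C-3 aryl), and both C-1 epimers converge. The step needs C- over O-arylation and no aldol or fluorene-forming C–H arylation: the CH2 is the only enolisable carbon, C-arylation gives a five- and O-arylation a seven-membered ring, and branching at C-2 hinders self-condensation. The triflate, born from the coumarin oxygen, puts the metal on the one ring-A carbon, meta to both methoxy groups, that electrophilic closure cannot reach.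

Step 12
Reactants: 22 the indane carbaldehyde; 23 4-methoxyphenylmagnesium bromide
Product: 24 [(1S,2R,3S)-2-DBF-4,6-dimethoxy-3-(4-methoxyphenyl)-2,3-dihydro-1H-inden-1-yl](4-methoxyphenyl)methanol (both carbinol epimers)
Conditions: 23 (1.5 equiv), THF, −78 °C; aq. NH4Cl
Reagents that add atoms: 4-methoxyphenylmagnesium bromide (23), COc1ccc([Mg]Br)cc1
Why: Grignard addition to the aldehyde at low temperature, where addition should outrun enolisation; the carbinol carbon need not be controlled because step 13 ionises it.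

Step 13
Reactants: 24 the carbinol
Product: 25 octa-O-methylstenophyllol B
Conditions: CF3CO2H (0.2 equiv), HFIP/CH2Cl2 1:1 (0.005 M), 0 °C to rt
Reagents that add atoms: none
Why: Intramolecular Friedel–Crafts alkylation in which the 4-methoxybenzylic cation holds the C-1 hydrogen in its plane to avoid A(1,3) strain and ring B, tethered through C-2, attacks with its activated ortho carbon from the C-2 side, which should close the eight-membered ring with the two methine hydrogens anti (new centre R), the trans indane ruling out the five-membered closure onto ring C.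

Step 14
Reactants: 25 octa-O-methylstenophyllol B
Product: 26 stenophyllol B
Conditions: BBr3 (20 equiv), CH2Cl2, −78 °C to rt; MeOH, then H2O
Reagents that add atoms: none
Why: Lewis-acid cleavage of the eight aryl methyl ethers; the benzylic C–O bond of the dihydrobenzofuran should survive at low temperature and would reclose trans if it opened, so no stereocentre is lost.

Compound list
1 | 2-bromo-4,6-dimethoxybenzaldehyde | COc1cc(OC)c(C=O)c(Br)c1 | starting material
2 | 2-bromo-6-hydroxy-4-methoxybenzaldehyde | COc1cc(O)c(C=O)c(Br)c1 | intermediate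
3 | 3,5-dimethoxyphenylmagnesium chloride | COc1cc(OC)cc([Mg]Cl)c1 | starting material
4 | 3-bromo-2-[(3,5-dimethoxyphenyl)(hydroxy)methyl]-5-methoxyphenol (racemic) | COc1cc(O)c(C(O)c2cc(OC)cc(OC)c2)c(Br)c1 | intermediate
5 | sodium 4-methylbenzenesulfinate | [Na+].[O-]S(=O)c1ccc(C)cc1 | starting material
6 | 3-bromo-2-[(3,5-dimethoxyphenyl)(4-methylbenzenesulfonyl)methyl]-5-methoxyphenol (racemic) | COc1cc(O)c(C(c2cc(OC)cc(OC)c2)S(=O)(=O)c2ccc(C)cc2)c(Br)c1 | intermediate
7 | 4,7,7-trimethyl-6-thiabicyclo[3.2.1]octane (isothiocineole; one enantiomer, though it and its salt 9 are drawn without stereodescriptors) | CC1CCC2CC1SC2(C)C | starting material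
8 | 4-methoxybenzyl bromide | COc1ccc(CBr)cc1 | starting material
9 | 6-(4-methoxybenzyl)-4,7,7-trimethyl-6-thiabicyclo[3.2.1]octan-6-ium trifluoromethanesulfonate | CC1CCC2CC1[S+](Cc1ccc(OC)cc1)C2(C)C.[O-]S(=O)(=O)C(F)(F)F | intermediate
10 | 3-bromo-2-[(3,5-dimethoxyphenyl)methylidene]-5-methoxycyclohexa-3,5-dien-1-one (ortho-quinone methide) | O=C1C=C(OC)C=C(Br)C1=Cc1cc(OC)cc(OC)c1 | intermediate
11 | (2R,3R)-4-bromo-3-(3,5-dimethoxyphenyl)-6-methoxy-2-(4-methoxyphenyl)-2,3-dihydro-1-benzofuran | Brc1cc(OC)cc2c1[C@@H](c3cc(OC)cc(OC)c3)[C@H](c3ccc(OC)cc3)O2 | intermediate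
12 | 5,7-dimethoxycoumarin | COc1cc(OC)c2ccc(=O)oc2c1 | starting material
13 | 4-methoxyphenylboronic acid | COc1ccc(cc1)B(O)O | starting material
14 | (4S)-5,7-dimethoxy-4-(4-methoxyphenyl)-3,4-dihydro-2H-chromen-2-one | COc1ccc([C@@H]2CC(=O)Oc3cc(OC)cc(OC)c32)cc1 | intermediate
15 | chlorozinc enolate of 14 | COc1ccc([C@@H]2C=C(O[Zn]Cl)Oc3cc(OC)cc(OC)c32)cc1 | intermediate
16 | (3S,4S)-3-DBF-5,7-dimethoxy-4-(4-methoxyphenyl)-3,4-dihydro-2H-chromen-2-one (3,4-trans) | COc1ccc([C@@H]2[C@@H](c4cc(OC)cc5c4[C@@H](c6cc(OC)cc(OC)c6)[C@H](c6ccc(OC)cc6)O5)C(=O)Oc3cc(OC)cc(OC)c32)cc1 | intermediate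
17 | (3S,4S)-3-DBF-5,7-dimethoxy-4-(4-methoxyphenyl)-3,4-dihydro-2H-chromen-2-ol (both anomers) | COc1ccc([C@@H]2[C@@H](c4cc(OC)cc5c4[C@@H](c6cc(OC)cc(OC)c6)[C@H](c6ccc(OC)cc6)O5)C(O)Oc3cc(OC)cc(OC)c32)cc1 | intermediate
18 | (methoxymethyl)triphenylphosphonium chloride | COC[P+](c1ccccc1)(c1ccccc1)c1ccccc1.[Cl-] | starting material
19 | potassium 2-[(1S,2R)-2-DBF-4-methoxy-1-(4-methoxyphenyl)but-3-en-1-yl]-3,5-dimethoxyphenolate (E/Z) | COc1ccc([C@@H](c2c(OC)cc(OC)cc2[O-])[C@@H](c4cc(OC)cc5c4[C@@H](c6cc(OC)cc(OC)c6)[C@H](c6ccc(OC)cc6)O5)C=COC)cc1.[K+] | intermediate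
20 | 2-[(1S,2R)-2-DBF-4-methoxy-1-(4-methoxyphenyl)but-3-en-1-yl]-3,5-dimethoxyphenyl trifluoromethanesulfonate (E/Z) | COc1ccc([C@@H](c2c(OC)cc(OC)cc2OS(=O)(=O)C(F)(F)F)[C@@H](c4cc(OC)cc5c4[C@@H](c6cc(OC)cc(OC)c6)[C@H](c6ccc(OC)cc6)O5)C=COC)cc1 | intermediate
21 | 2-[(1S,2S)-2-DBF-1-(4-methoxyphenyl)-4-oxobutyl]-3,5-dimethoxyphenyl trifluoromethanesulfonate | COc1ccc([C@@H](c2c(OC)cc(OC)cc2OS(=O)(=O)C(F)(F)F)[C@@H](c4cc(OC)cc5c4[C@@H](c6cc(OC)cc(OC)c6)[C@H](c6ccc(OC)cc6)O5)CC=O)cc1 | intermediate
22 | (1S,2R,3S)-2-DBF-4,6-dimethoxy-3-(4-methoxyphenyl)-2,3-dihydro-1H-indene-1-carbaldehyde (all-trans) | COc1ccc([C@H]2c3c(OC)cc(OC)cc3[C@@H](C=O)[C@@H]2c4cc(OC)cc5c4[C@@H](c6cc(OC)cc(OC)c6)[C@H](c6ccc(OC)cc6)O5)cc1 | intermediate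
23 | 4-methoxyphenylmagnesium bromide | COc1ccc([Mg]Br)cc1 | starting material
24 | [(1S,2R,3S)-2-DBF-4,6-dimethoxy-3-(4-methoxyphenyl)-2,3-dihydro-1H-inden-1-yl](4-methoxyphenyl)methanol (both carbinol epimers) | COc1ccc([C@H]2c3c(OC)cc(OC)cc3[C@@H](C(O)c7ccc(OC)cc7)[C@@H]2c4cc(OC)cc5c4[C@@H](c6cc(OC)cc(OC)c6)[C@H](c6ccc(OC)cc6)O5)cc1 | intermediate
25 | octa-O-methylstenophyllol B | COc1ccc([C@H]2c3c(OC)cc(OC)cc3[C@H]3[C@H](c4ccc(OC)cc4)c4c(OC)cc(OC)cc4[C@@H]4c5c(cc(OC)cc5[C@H]23)O[C@H]4c2ccc(OC)cc2)cc1 | intermediate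
26 | stenophyllol B | Oc1ccc([C@H]2c3c(O)cc(O)cc3[C@H]3[C@H](c4ccc(O)cc4)c4c(O)cc(O)cc4[C@@H]4c5c(cc(O)cc5[C@H]23)O[C@H]4c2ccc(O)cc2)cc1 | target

Total step count: 14. Longest linear sequence: 12 (steps 1, 2, 3, 5, 7, 8, 9, 10, 11, 12, 13, 14).

Steps most likely to fail

Step 11. The aldehyde enolate may self-condense or be dehydrogenated at palladium while oxidative addition to the hindered triflate is slow, and C–H arylation of the neighbouring anisyl ring to a fluorene may compete. The fallback sets out from 21 and comes back at 24; it changes the nucleophile to an aryl ketone enolate, which cannot self-condense. 21 is treated with 23 (THF, −78 °C) to give the secondary alcohol F1, which Dess–Martin periodinane oxidises to the aryl ketone F2. Palladium-catalysed intramolecular ketone α-arylation (Pd2(dba)3, XPhos, K3PO4, toluene, 100 °C) closes the same C-7a–C-1 bond to the aroylindane F3, whose C-1 should again equilibrate to all-trans. NaBH4 (MeOH/THF, 0 °C) then reduces F3 to 24.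

Step 13. The cation may lose the C-1 proton; re-protonation of the resulting styrene from its open face followed by five-membered closure onto ring C would drain the material, and the acid may open the benzofuran ether. The fallback sets out from 22 and comes back at 26; the electrophile becomes a neutral para-quinone methide, made and consumed without strong acid. 22 is treated with [4-(oxan-2-yloxy)phenyl]magnesium bromide (THF, −78 °C) to give the carbinol F4. Pyridinium p-toluenesulfonate with MeOH in HFIP removes the acetal and dehydrates the 4-hydroxybenzyl alcohol to the para-quinone methide F5, which ring B should attack in a vinylogous (1,6) Friedel–Crafts addition to give the ring-closed monophenol F6. BBr3 then cleaves its seven methyl ethers to 26.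

Step 7. Transmetallation and reductive elimination between two hindered partners may be slow, and ring opening of the aryl ester enolate to a ketene is the competing process. The fallback sets out from 14 and 11 and comes back at 16; it reverses the polarity. 14 is brominated through its lithium enolate (LiN(SiMe3)2, N-bromosuccinimide, THF, −78 °C) to the bromolactone F7, and 11 is converted by bromine–lithium exchange (t-BuLi, −78 °C) and ZnCl2 into the arylzinc chloride F8. A nickel-catalysed Negishi coupling of the secondary α-bromo ester (NiCl2(MeOCH2CH2OMe), 4,4'-di-tert-butyl-2,2'-bipyridine, THF/DMA, 0 °C) should join them through an α-acyl radical, and Et3N then equilibrates C-3 to the trans lactone 16.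

Further compounds
F1 | step 11 | 2-[(1S,2S)-2-DBF-4-hydroxy-1,4-bis(4-methoxyphenyl)butyl]-3,5-dimethoxyphenyl trifluoromethanesulfonate (both carbinol epimers) | COc1ccc([C@@H](c2c(OC)cc(OC)cc2OS(=O)(=O)C(F)(F)F)[C@@H](c4cc(OC)cc5c4[C@@H](c6cc(OC)cc(OC)c6)[C@H](c6ccc(OC)cc6)O5)CC(O)c3ccc(OC)cc3)cc1
F2 | step 11 | 2-[(1S,2S)-2-DBF-1,4-bis(4-methoxyphenyl)-4-oxobutyl]-3,5-dimethoxyphenyl trifluoromethanesulfonate | COc1ccc([C@@H](c2c(OC)cc(OC)cc2OS(=O)(=O)C(F)(F)F)[C@@H](c4cc(OC)cc5c4[C@@H](c6cc(OC)cc(OC)c6)[C@H](c6ccc(OC)cc6)O5)CC(=O)c3ccc(OC)cc3)cc1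
F3 | step 11 | [(1S,2R,3S)-2-DBF-4,6-dimethoxy-3-(4-methoxyphenyl)-2,3-dihydro-1H-inden-1-yl](4-methoxyphenyl)methanone | COc1ccc([C@H]2c3c(OC)cc(OC)cc3[C@@H](C(=O)c7ccc(OC)cc7)[C@@H]2c4cc(OC)cc5c4[C@@H](c6cc(OC)cc(OC)c6)[C@H](c6ccc(OC)cc6)O5)cc1
F4 | step 13 | analogue of 24 with a 4-(oxan-2-yloxy)phenyl group on the carbinol carbon (indane configured as in 22) | COc1ccc([C@H]2c3c(OC)cc(OC)cc3[C@@H](C(O)c7ccc(OC8CCCCO8)cc7)[C@@H]2c4cc(OC)cc5c4[C@@H](c6cc(OC)cc(OC)c6)[C@H](c6ccc(OC)cc6)O5)cc1
F5 | step 13 | 4-{[2-DBF-4,6-dimethoxy-3-(4-methoxyphenyl)-2,3-dihydro-1H-inden-1-yl]methylidene}cyclohexa-2,5-dien-1-one (indane configured as in 22) | COc1ccc([C@H]2c3c(OC)cc(OC)cc3[C@@H](C=C7C=CC(=O)C=C7)[C@@H]2c4cc(OC)cc5c4[C@@H](c6cc(OC)cc(OC)c6)[C@H](c6ccc(OC)cc6)O5)cc1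
F6 | step 13 | hepta-O-methylstenophyllol B with the free phenol on the aryl group of the eight-membered-ring diarylmethine | COc1ccc([C@H]2c3c(OC)cc(OC)cc3[C@H]3[C@H](c4ccc(O)cc4)c4c(OC)cc(OC)cc4[C@@H]4c5c(cc(OC)cc5[C@H]23)O[C@H]4c2ccc(OC)cc2)cc1
F7 | step 7 | (4S)-3-bromo-5,7-dimethoxy-4-(4-methoxyphenyl)-3,4-dihydro-2H-chromen-2-one (both C-3 epimers) | COc1ccc([C@@H]2C(Br)C(=O)Oc3cc(OC)cc(OC)c32)cc1
F8 | step 7 | chloro[(2R,3R)-3-(3,5-dimethoxyphenyl)-6-methoxy-2-(4-methoxyphenyl)-2,3-dihydro-1-benzofuran-4-yl]zinc | Cl[Zn]c1cc(OC)cc2c1[C@@H](c3cc(OC)cc(OC)c3)[C@H](c3ccc(OC)cc3)O2
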